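The rate constants belong to no real substance; the result is computed.

If you would rather test a figure than trust it, ask what the yield does when each given number is wrong. Here that means theta, the closed flask where everything is charged at once.

| setting | alpha | eta | beta | theta |
|---|---|---|---|---|
| substrate | 0.20 M | 0.20 M | 0.20 M (fed, over 2.00 h) | 0.20 M |
| partner | 0.400 M (fed, over 2.00 h) | 0.400 M | 0.400 M | 0.400 M |
| free catalyst | 1.0 mM | 1.0 mM | 1.0 mM | 1.0 mM |
| impurity | 0.12 mM | 0.12 mM | 0.12 mM | 0.12 mM |
| time | 2.0 h |  | 2.0 h | 2.0 h |
| remark | all but partner at the start; partner goes in evenly over 2.00 h, the run ends at 2.0 h | a single well-mixed tank run continuously and read at steady state, 2.0 h in it on average | a stirred flask in which substrate is dosed at a steady rate over 2.00 h without added volume, worked up at 2.0 h | a closed flask charged with all of it at once and left for 2.0 h |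

1. the set-up with the highest amount of target at the outlet or at the end, in percent of the substrate put in ("none" if the first two lie within 2 percentage points) (alpha / eta / beta / theta / none)
2. amount of target at the outlet or at the end, in percent of the substrate put in, alpha
3. amount of target at the outlet or at the end, in percent of the substrate put in, eta
4. amount of target at the outlet or at the end, in percent of the substrate put in, beta
5. amount of target at the outlet or at the end, in percent of the substrate put in, theta

- two of one species on the left: rate k times its square, two consumed each time
- the stated concentrations are those of everything mixed, before any reaction; amounts are the same in each set-up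
- the feed brings no volume worth counting
- run time (alpha): 2.0 h

In theta, catalyst intermediate A binds substrate, and catalyst intermediate B then goes forward with a share of 0.445 and otherwise falls back, so the working constant is 1.58 M⁻¹ s⁻¹ and substrate falls pseudo-first-order in catalyst intermediate A. That intermediate dies by its own square, so its time integral grows as a logarithm. I count as live the catalyst the impurity leaves, 0.880 mM, hold it all as catalyst intermediate A from the start, and call twice the death constant times live catalyst times run time the death count, 22.8. Substrate left is then 1 plus that count, raised to minus the exhaustion exponent, the working constant over twice the death constant, 0.439, which gives 24.9 %.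

Now the errors. Halving the live catalyst moves that figure to 33.1 %, while doubling the death constant moves it to 43.0 %, further, so the constants of steps 2, 3 and 5 must be known well and the catalyst charge less so. Step 4 does not enter the exponent, and capture by partner, at its charge, runs faster than step 3. Catalyst standing outside catalyst intermediate A does not enter its death step, so I commit to a reckoned floor for target in theta, 75.1 %, and reckon no further for the other flasks.

The forecast gives 83 % for alpha, 64 % for eta, 28 % for beta and 81 % for theta, and names none as best, its ground being: “alpha and theta are too close to separate”.

    partner + free catalyst → catalyst intermediate A (k1 = 7.44 M⁻¹ s⁻¹)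
    substrate + catalyst intermediate A ⇌ catalyst intermediate B (K2 = 4.8 M⁻¹, k2 = 3.55 M⁻¹ s⁻¹)
    catalyst intermediate B → by-product + catalyst intermediate C (k3 = 0.593 s⁻¹)
    catalyst intermediate C → free catalyst + target (k4 = 0.758 s⁻¹)
    2 catalyst intermediate A → spent catalyst A (k5 = 1.80 M⁻¹ s⁻¹)
    free catalyst + impurity → spent catalyst B (k6 = 1310 M⁻¹ s⁻¹)

The simulation gives alpha as best, with 84.6 % for alpha, 64.4 % for eta, 26.4 % for beta and 81.5 % for theta, so alpha leads theta by 3.1 percentage points, more than the margin. In theta at 2.00 h, spent catalyst A holds 81.4 % of the catalyst charged. With the exponent 0.439, a run ten times as long is reckoned to multiply substrate left by 0.364, which reckons theta from 18.5 % down to 6.73 %, where the flask shows 5.07 % at 20.0 h, and alpha from 15.4 % down to 5.61 %, where the flask shows 3.74 % at 20.0 h.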